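**Plan**

1. Cuts, in retrosynthetic order: (a) the pyran O–CH(nonenyl) bond; (b) the bond from that CH to the methyl-bearing ring-alkene carbon; (c) in one stroke, the lactone O–C bond at the quaternary cyclopentane carbon and the CH–CH bond joining the cyclopentane methine to the neighbouring ring-fusion methine; (d) the epoxide, the C–CO2H bond and the carbinol–alkyne bond of the open chain; (e) the cyclopentene.
2. Enabling feature: the quaternary bridgehead of the 2-oxabicyclo[2.2.2]octanone carries both the pyran oxygen and the lactone carbonyl and is bonded to the ring-fusion CH. This array is a glycidic acid in disguise (pyran O = epoxide O). The O-bearing cyclopentane carbon and its CH neighbour are a cyclopentene C=C that can reach the epoxide CH through a six-membered chair.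
3. Forward ring order: cyclopentene (enyne metathesis) → carbocyclic six-ring and bridged lactone together (key step, which frees the bridgehead OH) → temporary oxasiline ring → dihydropyran.
4. Stereochemistry: the cyclopentanol carbon comes from (R)-epichlorohydrin; the carbinol beside the quaternary centre from a ligand-controlled diyne addition; the quaternary carbon and its neighbour from a Sharpless epoxidation (the neighbour is inverted in the key step); the two ring-fusion carbons from the chair transition state and the tether; the pyran CH from a CBS-derived carbinol by syn-SN2′ chirality transfer.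

Key step: step 14

Assumption (chemistry): (S,S)-ProPhenol is taken to add the diyne to the Si face of aldehyde 8 (R-carbinol); if the sense is the reverse, the (R,R)-ligand is used.

**Route**

Step 1
Reactants: 1 (R)-epichlorohydrin
Product: 2 (2R)-1-chloropent-4-en-2-ol
Conditions: CH2=CHMgBr, CuI (10 mol%), THF, −40 °C
Reagents that add atoms: vinylmagnesium bromide C=C[Mg]Br
Why: Copper-catalysed Grignard opening of the terminal epoxide at its CH2 carbon (SN2) should leave the C–O stereocentre untouched.

Step 2
Reactants: 2 (2R)-1-chloropent-4-en-2-ol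
Product: 4 (4R)-hept-1-en-6-yn-4-ol, via (2R)-2-allyloxirane 3 (not isolated)
Conditions: LiC≡CH·H2NCH2CH2NH2 (3 equiv), DMSO, 0 °C to rt
Reagents that add atoms: lithium acetylide [Li+].[C-]#C
Why: The acetylide first closes the chlorohydrin to epoxide 3 (intramolecular Williamson reaction) and then opens it at the CH2 terminus, so the carbinol configuration is retained.

Step 3
Reactants: 4 (4R)-hept-1-en-6-yn-4-ol
Product: 5 TBS ether of 4
Conditions: TBSCl, imidazole, DMF, rt
Reagents that add atoms: tert-butyldimethylsilyl chloride CC(C)(C)[Si](C)(C)Cl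
Why: Standard silylation of a secondary alcohol protects the future cyclopentanol oxygen.

Step 4
Reactants: 5 TBS ether of 4
Product: 6 (1R)-3-ethenylcyclopent-3-en-1-yl TBS ether
Conditions: first-generation Grubbs catalyst RuCl2(PCy3)2(=CHPh) (3 mol%), ethylene (1 atm), CH2Cl2, rt
Reagents that add atoms: none
Why: Ring-closing enyne metathesis of the 1,6-enyne in the exo mode should give the 1-vinylcyclopentene with the ring C=C where the key step needs it, and no stereocentre is touched.

Step 5
Reactants: 6 (1R)-3-ethenylcyclopent-3-en-1-yl TBS ether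
Product: 7 2-[(4R)-4-(TBSO)cyclopent-1-en-1-yl]ethanol
Conditions: 9-BBN, THF, 0 °C to rt; then NaOH, H2O2, 0 °C
Reagents that add atoms: hydrogen peroxide OO
Why: Hydroboration–oxidation with the bulky 9-BBN should take place only at the terminal vinyl group of the 1,3-diene with boron on the CH2 terminus, giving the homoallylic alcohol.

Step 6
Reactants: 7 2-[(4R)-4-(TBSO)cyclopent-1-en-1-yl]ethanol
Product: 8 2-[(4R)-4-(TBSO)cyclopent-1-en-1-yl]acetaldehyde
Conditions: Dess–Martin periodinane, NaHCO3, CH2Cl2, 0 °C; used at once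
Reagents that add atoms: none
Why: Buffered Dess–Martin oxidation gives the β,γ-unsaturated aldehyde without a base that would move the double bond into conjugation.

Step 7
Reactants: 9 1,4-dichlorobut-2-yne
Product: 11 penta-1,3-diyne, via sodium buta-1,3-diynide 10 (not isolated)
Conditions: NaNH2 (3 equiv), liquid NH3, −40 °C; then MeI; taken up in toluene
Reagents that add atoms: iodomethane CI
Why: Double dehydrochlorination of the propargylic dichloride gives the butadiynide, which is C-methylated (acetylide alkylation) to the volatile diyne, kept in solution.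

Step 8
Reactants: 8 2-[(4R)-4-(TBSO)cyclopent-1-en-1-yl]acetaldehyde; 11 penta-1,3-diyne
Product: 12 (2R)-1-[(4R)-4-(TBSO)cyclopent-1-en-1-yl]hepta-3,5-diyn-2-ol
Conditions: Me2Zn (3 equiv), (S,S)-ProPhenol (20 mol%), Ph3P=O (40 mol%), toluene, 4 °C, slow addition of 8
Reagents that add atoms: none
Why: Zinc–ProPhenol-catalysed enantioselective alkynylation with a 1,3-diyne should add the diynylzinc to the Si face of the aldehyde inside the dinuclear zinc pocket, setting the (R)-carbinol.

Step 9
Reactants: 12 (2R)-diynol
Product: 13 (2R,3Z)-3-(tributylstannyl)hept-3-en-5-yn-2-ol derivative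
Conditions: Bu3SnH (1.05 equiv), [Cp*RuCl]4 (2.5 mol%), CH2Cl2, rt
Reagents that add atoms: tributyltin hydride CCCC[SnH](CCCC)CCCC
Why: Ruthenium-catalysed trans-hydrostannation directed by the propargylic hydroxyl (O–H···Cl–Ru hydrogen bond) should put tin on the alkyne carbon next to the carbinol and hydrogen trans to it, giving the Z-alkenylstannane and leaving the distal alkyne alone.

Step 10
Reactants: 13 Z-alkenylstannane
Product: 14 TBS ether of 13
Conditions: TBSCl, imidazole, DMAP (cat.), DMF, rt
Reagents that add atoms: tert-butyldimethylsilyl chloride CC(C)(C)[Si](C)(C)Cl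
Why: Standard silylation masks the carbinol before the organolithium and oxidation steps.

Step 11
Reactants: 14 TBS ether of 13
Product: 16 (2E)-2-substituted hex-2-en-4-yn-1-ol, via alkenyllithium 15 (not isolated)
Conditions: n-BuLi, THF, −78 °C; then (CH2O)n, −78 to 0 °C
Reagents that add atoms: formaldehyde C=O
Why: Tin–lithium exchange proceeds with retention of alkene geometry and the alkenyllithium is hydroxymethylated by formaldehyde, which places CH2OH cis to the propynyl group.

Step 12
Reactants: 16 (2E)-enynol
Product: 17 (2S,3R)-epoxy alcohol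
Conditions: Ti(OiPr)4 (10 mol%), L-(+)-diethyl tartrate (12 mol%), t-BuOOH, 4 Å MS, CH2Cl2, −20 °C
Reagents that add atoms: tert-butyl hydroperoxide CC(C)(C)OO
Why: Sharpless asymmetric epoxidation of the primary allylic alcohol is chemoselective over the cyclopentene and, with the L-tartrate, should deliver oxygen to the face that gives the (2S,3R)-epoxide (reagent control), fixing the quaternary carbon and the propargylic carbon that is inverted later.

Step 13
Reactants: 17 (2S,3R)-epoxy alcohol
Product: 19 (2S,3R)-epoxy acid, via epoxy aldehyde 18 (not isolated)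
Conditions: TEMPO (20 mol%), PhI(OAc)2 (2.5 equiv), MeCN/pH 7 buffer, rt; used crude
Reagents that add atoms: water O
Why: TEMPO/PhI(OAc)2 oxidation in buffered aqueous acetonitrile takes the primary alcohol through the aldehyde hydrate to the acid without touching epoxide, alkyne, alkene or silyl ethers.

Step 14
Reactants: 19 (2S,3R)-epoxy acid
Product: 20 (1R,3R,5R,6S,7S,11R)-3,11-bis(TBSO)-7-hydroxy-6-(prop-1-yn-1-yl)-9-oxatricyclo[5.2.2.0^{1,5}]undecan-8-one
Conditions: Ph4PBF4 (20 mol%), HFIP (0.01 M), 0 °C to rt
Reagents that add atoms: none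
Why: Proposed new method: hydrogen-bond activation of the propargylic glycidic acid lets the cyclopentene C=C open the epoxide at its CH carbon from the back, the tertiary cyclopentyl cation so formed is captured by the carboxyl group on the former epoxide carbon, and the epoxide oxygen is left as the bridgehead tertiary alcohol. The closest known reaction types are the epoxide-initiated cation–olefin cyclization (promoted by HFIP or Lewis acids) and the carboxylic-acid termination of cationic cyclizations, as in the acid lactonization of 4-alkylcyclohex-3-enecarboxylic acids. The carbocycle closes 6-endo-trig at the alkene (exo with respect to the breaking epoxide C–O bond) through a chair, and the lactone closes by transannular capture of the cation by the axial carboxyl once the chair flips to a boat, giving the 2-oxabicyclo[2.2.2]octanone. The propargylic carbon is inverted by the backside attack, which also forces the old epoxide oxygen equatorial and the carboxyl axial; the ring-fusion CH follows from the chair (cyclopentene CH2 equatorial, H axial and cis to CO2H); the oxygenated ring-fusion carbon is set by the tether, since only the axial carboxyl reaches the cation, which amounts to anti addition of C and O across the alkene and a cis-hydrindane. The step needs Markovnikov 6-endo closure (tertiary rather than secondary cation), opening at the propargylic CH rather than at the carboxyl-bearing quaternary epoxide carbon (electronic and steric bias of a glycidic acid), and termination by carboxyl rather than by the freed equatorial hydroxyl, which would have to form a strained 7-oxabicyclo[2.2.1]heptane that the acidic medium can reopen and funnel to the lactone.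

Step 15
Reactants: 20 hydroxy lactone
Product: 22 cyclic alkenylsiloxane, via dimethylsilyl ether 21 (not isolated)
Conditions: Me2SiHCl, Et3N, DMAP (cat.), CH2Cl2, 0 °C; filter, concentrate; then [Cp*Ru(MeCN)3]PF6 (5 mol%), CH2Cl2, 0 °C to rt
Reagents that add atoms: chlorodimethylsilane C[SiH](C)Cl
Why: Silylation of the only free hydroxyl is followed by ruthenium-catalysed intramolecular trans-hydrosilylation of the homopropargylic silyl ether in the 6-endo-dig mode, which puts silicon on the methyl-bearing alkyne carbon and fixes the Z trisubstituted alkene inside the oxasiline ring.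

Step 16
Reactants: 23 octanoyl chloride
Product: 24 (1E)-1-chlorodec-1-en-3-one
Conditions: HC≡CH (bubbled), AlCl3, CH2Cl2, 0 °C
Reagents that add atoms: acetylene C#C
Why: Friedel–Crafts-type acylation of acetylene by the acyl chloride–AlCl3 complex with chloride capture gives the (E)-β-chlorovinyl ketone.

Step 17
Reactants: 24 (1E)-1-chlorodec-1-en-3-one
Product: 25 (1E)-1-iododec-1-en-3-one
Conditions: NaI, acetone, reflux
Reagents that add atoms: sodium iodide [Na+].[I-]
Why: Halide exchange by conjugate addition–elimination (Finkelstein-type) on the β-chlorovinyl ketone gives the thermodynamically favoured E iodide.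

Step 18
Reactants: 25 (1E)-1-iododec-1-en-3-one
Product: 26 (1E,3R)-1-iododec-1-en-3-ol
Conditions: (S)-2-methyl-CBS-oxazaborolidine (20 mol%), BH3·SMe2, THF, −30 °C
Reagents that add atoms: none
Why: Corey–Bakshi–Shibata reduction, with the alkenyl group acting as the large substituent, should give the (R)-allylic alcohol with the (S)-catalyst.

Step 19
Reactants: 22 cyclic alkenylsiloxane; 26 (1E,3R)-1-iododec-1-en-3-ol
Product: 28 tetraol dienol, via bis-silyl dienol 27 (not isolated)
Conditions: Pd2(dba)3 (5 mol%, zerovalent palladium), TBAF·3H2O (8 equiv), THF, rt, 30 min for coupling, then 24 h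
Reagents that add atoms: none
Why: Fluoride-promoted Hiyama–Denmark cross-coupling of the cyclic alkenylsiloxane with the alkenyl iodide proceeds with retention at both alkenes to give the (1Z,3E)-diene and frees the bridgehead hydroxyl, and the excess fluoride then cleaves both silyl ethers.

Step 20
Reactants: 28 tetraol dienol
Product: 29 CNP0127096.2 (target)
Conditions: PdCl2(MeCN)2 (10 mol%, divalent palladium), THF, 0 °C
Reagents that add atoms: none
Why: Dehydrative cyclization of the hydroxy allylic alcohol (oxypalladation then β-hydroxide elimination, net syn SN2′) should transfer the (R)-carbinol chirality to the new pyran CH and form the E alkene, the bridgehead hydroxyl being the only one that can reach the diene through a six-membered ring.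

**Compound list**

1 | (R)-epichlorohydrin, (2R)-2-(chloromethyl)oxirane | ClC[C@H]1CO1 | starting material
2 | (2R)-1-chloropent-4-en-2-ol | ClC[C@H](O)CC=C | intermediate
3 | (2R)-2-(prop-2-en-1-yl)oxirane | C=CC[C@@H]1CO1 | intermediate
4 | (4R)-hept-1-en-6-yn-4-ol | C=CC[C@@H](O)CC#C | intermediate
5 | tert-butyl[(4R)-hept-1-en-6-yn-4-yloxy]dimethylsilane | C=CC[C@@H](O[Si](C)(C)C(C)(C)C)CC#C | intermediate
6 | tert-butyl{[(1R)-3-ethenylcyclopent-3-en-1-yl]oxy}dimethylsilane | C=CC1=CC[C@@H](O[Si](C)(C)C(C)(C)C)C1 | intermediate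
7 | 2-[(4R)-4-(tert-butyldimethylsilyloxy)cyclopent-1-en-1-yl]ethan-1-ol | OCCC1=CC[C@@H](O[Si](C)(C)C(C)(C)C)C1 | intermediate
8 | 2-[(4R)-4-(tert-butyldimethylsilyloxy)cyclopent-1-en-1-yl]acetaldehyde | O=CCC1=CC[C@@H](O[Si](C)(C)C(C)(C)C)C1 | intermediate
9 | 1,4-dichlorobut-2-yne | ClCC#CCCl | starting material
10 | sodium buta-1,3-diyn-1-ide | [Na+].[C-]#CC#C | intermediate
11 | penta-1,3-diyne | CC#CC#C | intermediate
12 | (2R)-1-[(4R)-4-(tert-butyldimethylsilyloxy)cyclopent-1-en-1-yl]hepta-3,5-diyn-2-ol | CC#CC#C[C@H](O)CC1=CC[C@@H](O[Si](C)(C)C(C)(C)C)C1 | intermediate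
13 | (2R,3Z)-1-[(4R)-4-(tert-butyldimethylsilyloxy)cyclopent-1-en-1-yl]-3-(tributylstannyl)hept-3-en-5-yn-2-ol | CC#C/C=C(\[Sn](CCCC)(CCCC)CCCC)[C@H](O)CC1=CC[C@@H](O[Si](C)(C)C(C)(C)C)C1 | intermediate
14 | TBS ether of 13 at the C-2 hydroxyl (2R,3Z) | CC#C/C=C(\[Sn](CCCC)(CCCC)CCCC)[C@H](O[Si](C)(C)C(C)(C)C)CC1=CC[C@@H](O[Si](C)(C)C(C)(C)C)C1 | intermediate
15 | alkenyllithium from 14 (lithium in place of tin, same geometry) | CC#C/C=C(\[Li])[C@H](O[Si](C)(C)C(C)(C)C)CC1=CC[C@@H](O[Si](C)(C)C(C)(C)C)C1 | intermediate
16 | (2E)-2-[(1R)-1-(tert-butyldimethylsilyloxy)-2-[(4R)-4-(tert-butyldimethylsilyloxy)cyclopent-1-en-1-yl]ethyl]hex-2-en-4-yn-1-ol | CC#C/C=C(\CO)[C@H](O[Si](C)(C)C(C)(C)C)CC1=CC[C@@H](O[Si](C)(C)C(C)(C)C)C1 | intermediate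
17 | [(2S,3R)-2-[(1R)-1-(tert-butyldimethylsilyloxy)-2-[(4R)-4-(tert-butyldimethylsilyloxy)cyclopent-1-en-1-yl]ethyl]-3-(prop-1-yn-1-yl)oxiran-2-yl]methanol | OC[C@@]1(O[C@@H]1C#CC)[C@H](O[Si](C)(C)C(C)(C)C)CC2=CC[C@@H](O[Si](C)(C)C(C)(C)C)C2 | intermediate
18 | (2S,3R)-oxirane-2-carbaldehyde corresponding to 17 | O=C[C@@]1(O[C@@H]1C#CC)[C@H](O[Si](C)(C)C(C)(C)C)CC2=CC[C@@H](O[Si](C)(C)C(C)(C)C)C2 | intermediate
19 | (2S,3R)-2-[(1R)-1-(tert-butyldimethylsilyloxy)-2-[(4R)-4-(tert-butyldimethylsilyloxy)cyclopent-1-en-1-yl]ethyl]-3-(prop-1-yn-1-yl)oxirane-2-carboxylic acid | OC(=O)[C@@]1(O[C@@H]1C#CC)[C@H](O[Si](C)(C)C(C)(C)C)CC2=CC[C@@H](O[Si](C)(C)C(C)(C)C)C2 | intermediate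
20 | (1R,3R,5R,6S,7S,11R)-3,11-bis(tert-butyldimethylsilyloxy)-7-hydroxy-6-(prop-1-yn-1-yl)-9-oxatricyclo[5.2.2.0^{1,5}]undecan-8-one | O[C@@]23C(=O)O[C@]4(C[C@H](O[Si](C)(C)C(C)(C)C)C[C@@H]4[C@H]2C#CC)C[C@H]3O[Si](C)(C)C(C)(C)C | intermediate
21 | 7-O-dimethylsilyl ether of 20 | C[SiH](C)O[C@@]23C(=O)O[C@]4(C[C@H](O[Si](C)(C)C(C)(C)C)C[C@@H]4[C@H]2C#CC)C[C@H]3O[Si](C)(C)C(C)(C)C | intermediate
22 | cyclic alkenylsiloxane: bridgehead O and the methyl-bearing alkene carbon of 20 joined through SiMe2 in a six-membered 1,2-oxasiline ring (Z alkene in the ring) | C[Si]1(C)O[C@@]23C(=O)O[C@]4(C[C@H](O[Si](C)(C)C(C)(C)C)C[C@@H]4[C@H]2C=C1C)C[C@H]3O[Si](C)(C)C(C)(C)C | intermediate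
23 | octanoyl chloride | CCCCCCCC(=O)Cl | starting material
24 | (1E)-1-chlorodec-1-en-3-one | CCCCCCCC(=O)/C=C/Cl | intermediate
25 | (1E)-1-iododec-1-en-3-one | CCCCCCCC(=O)/C=C/I | intermediate
26 | (1E,3R)-1-iododec-1-en-3-ol | CCCCCCC[C@@H](O)/C=C/I | intermediate
27 | (1R,3R,5R,6R,7S,11R)-3,11-bis(tert-butyldimethylsilyloxy)-7-hydroxy-6-[(1Z,3E,5R)-5-hydroxy-2-methyldodeca-1,3-dien-1-yl]-9-oxatricyclo[5.2.2.0^{1,5}]undecan-8-one | O[C@@]23C(=O)O[C@]4(C[C@H](O[Si](C)(C)C(C)(C)C)C[C@@H]4[C@H]2/C=C(C)\C=C\[C@H](O)CCCCCCC)C[C@H]3O[Si](C)(C)C(C)(C)C | intermediate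
28 | (1R,3R,5R,6R,7S,11R)-3,7,11-trihydroxy-6-[(1Z,3E,5R)-5-hydroxy-2-methyldodeca-1,3-dien-1-yl]-9-oxatricyclo[5.2.2.0^{1,5}]undecan-8-one | O[C@@]23C(=O)O[C@]4(C[C@H](O)C[C@@H]4[C@H]2/C=C(C)\C=C\[C@H](O)CCCCCCC)C[C@H]3O | intermediate
29 | CNP0127096.2: dihydropyran-fused, cyclopentane-fused 2-oxabicyclo[2.2.2]octanone with two secondary hydroxyls and an (E)-non-1-enyl group | CCCCCCC/C=C/[C@H]1O[C@@]23C(=O)O[C@]4(C[C@H](O)C[C@@H]4[C@H]2C=C1C)C[C@H]3O | target

**Count and risks**

Total step count: 20. Longest linear sequence: 16 steps (steps 1–6, 8–15, 19, 20).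

Step 14 (labelled step). What may go wrong: the propargylic C–O bond may ionize before the alkene attacks, so that inversion and the chair preference are lost; the cation may be lost by elimination or captured by the freed hydroxyl; the epoxide may undergo a semipinacol shift. Fallback with known chemistry, making the C–C and the C–O bond in separate operations: from 17, the primary alcohol is silylated (TBSCl, imidazole, DMF) to give tris-silyl ether F1. A classical Lewis-acid epoxide-initiated cation–olefin cyclization with chloride capture (SnCl4, CH2Cl2, −78 °C) gives tertiary chloride F2. The primary silyl ether is removed selectively (HF·pyridine, pyridine, THF, 0 °C) to give chloro diol F3, and TEMPO/PhI(OAc)2 oxidation gives chloro acid F4. Silver-assisted ionization of the tertiary chloride (AgOTf, 2,6-di-tert-butylpyridine, CH2Cl2, 0 °C) closes the lactone, and the route is rejoined at 20.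

Step 19. What may go wrong: transmetalation of the hindered, methyl-substituted alkenylsiloxane may be slow and give way to protodesilylation; the long exposure to basic fluoride may epimerize the β-hydroxy lactone carbinol by retro-aldol and re-aldol. Fallback without fluoride in the coupling: from 22, ipso-iododesilylation with retention (N-iodosuccinimide, HFIP, 0 °C) gives alkenyl iodide F5 with both silyl ethers intact. Iodide 26 is converted into stannane F6 (Bu3SnSnBu3, Pd(PPh3)4, THF). Stille coupling of F5 with F6 (Pd2(dba)3, AsPh3, CuI, DMF) gives 27, now isolated, and buffered desilylation (TBAF, AcOH, THF) rejoins the route at 28.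

Step 20. What may go wrong: the tertiary hydroxyl next to the lactone carbonyl is a weak nucleophile, so ionization of the dienyl alcohol may win and chirality transfer be lost, or the allylic hydroxyl may transpose. Fallback that sets the pyran CH by hydride delivery instead of C–O bond formation: from 22 via alkenyl iodide F5 (made as above), carbonylative Stille coupling under CO (1 atm; Pd2(dba)3, AsPh3, DMF) with alkenylstannane F7 (from non-1-yne, Cp2Zr(H)Cl then Bu3SnCl) gives Z-dienone F8. Reductive etherification (Et3SiH, TMSOTf, CH2Cl2, −78 °C) goes through the cyclic oxocarbenium ion, where hydride should enter anti to the axial lactone carbon on the neighbouring quaternary centre, and gives bis-silyl ether F9. Desilylation (TBAF, AcOH, THF) rejoins the route at 29.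

Further compounds
F1 | step 14 | tris-silyl ether (primary TBS ether of 17) | CC(C)(C)[Si](C)(C)OC[C@@]1(O[C@@H]1C#CC)[C@H](O[Si](C)(C)C(C)(C)C)CC2=CC[C@@H](O[Si](C)(C)C(C)(C)C)C2
F2 | step 14 | tertiary chloride (cis-hydrindane with ring-fusion C–Cl, free tertiary alcohol, CH2OTBS) | O[C@@]1(CO[Si](C)(C)C(C)(C)C)[C@H](C#CC)[C@H]2C[C@@H](O[Si](C)(C)C(C)(C)C)C[C@@]2(Cl)C[C@H]1O[Si](C)(C)C(C)(C)C
F3 | step 14 | chloro diol (primary alcohol of F2 freed) | O[C@@]1(CO)[C@H](C#CC)[C@H]2C[C@@H](O[Si](C)(C)C(C)(C)C)C[C@@]2(Cl)C[C@H]1O[Si](C)(C)C(C)(C)C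
F4 | step 14 | chloro acid (α-hydroxy acid with tertiary chloride) | O[C@@]1(C(O)=O)[C@H](C#CC)[C@H]2C[C@@H](O[Si](C)(C)C(C)(C)C)C[C@@]2(Cl)C[C@H]1O[Si](C)(C)C(C)(C)C
F5 | step 19 | alkenyl iodide (20 with a (1Z)-2-iodoprop-1-enyl group in place of propynyl) | O[C@@]23C(=O)O[C@]4(C[C@H](O[Si](C)(C)C(C)(C)C)C[C@@H]4[C@H]2/C=C(C)\I)C[C@H]3O[Si](C)(C)C(C)(C)C
F6 | step 19 | (1E,3R)-1-(tributylstannyl)dec-1-en-3-ol | CCCCCCC[C@@H](O)/C=C/[Sn](CCCC)(CCCC)CCCC
F7 | step 20 | (E)-tributyl(non-1-en-1-yl)stannane | CCCCCCC/C=C/[Sn](CCCC)(CCCC)CCCC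
F8 | step 20 | Z-dienone (cross-conjugated ketone on the lactone core, free bridgehead hydroxyl) | O[C@@]23C(=O)O[C@]4(C[C@H](O[Si](C)(C)C(C)(C)C)C[C@@H]4[C@H]2/C=C(C)\C(=O)/C=C/CCCCCCC)C[C@H]3O[Si](C)(C)C(C)(C)C
F9 | step 20 | bis-silyl ether of the target | CCCCCCC/C=C/[C@H]1O[C@@]23C(=O)O[C@]4(C[C@H](O[Si](C)(C)C(C)(C)C)C[C@@H]4[C@H]2C=C1C)C[C@H]3O[Si](C)(C)C(C)(C)C
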